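Ring A (C1–OH, C2–OAr, C5–Br, C6–Br) is a 3,4-dibromocatechol, so its C1–O and C2–O bonds are disconnected together back to dioxygen and 1,2-dibromobenzene. A whole-cell toluene dioxygenase oxidation should add both oxygens across the ring bond flanking bromine in one operation, giving a cis-dihydrodiol whose hydroxyls differ: the future C2–O lies beside a CH=CH unit, the future C1–O beside C–Br. The less hindered C2 oxygen is then arylated with a bis(2,4-dibromophenyl)iodonium salt, and oxidation of the C1 carbinol gives a dienone that enolizes to the target. The precursor of the key step is the commercial arene itself.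

Key step: step 1

Remark on the chemistry: the dihydrodiol is assumed to be the (1S,2S) enantiomer by analogy with the bromobenzene metabolite. This has no bearing on the achiral target, because both stereocentres are removed in step 4. Ring A locants (C1 OH, C2 OAr, C5/C6 Br) are those of the target; ring B is the 2,4-dibromophenyl group.

Step 1
Reactants: 1 1,2-dibromobenzene; 2 dioxygen
Product: 3 (1S,2S)-3,4-dibromocyclohexa-3,5-diene-1,2-diol (cis-diol)
Conditions: E. coli JM109(pDTG601) whole cells (toluene dioxygenase, IPTG-induced), glucose, air, mineral salts medium pH 7.2, 30 °C; EtOAc extraction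
Reagents that add atoms: none
Why: The Rieske-type non-heme iron dioxygenase binds the arene beside its mononuclear iron centre, activates dioxygen with two electrons relayed from NADH (regenerated by the cells from glucose) and delivers both oxygen atoms to one face of one ring bond; this is the enzymatic arene cis-dihydroxylation known for bromobenzene and for ortho-dihalobenzenes in recombinant whole cells. No ring is closed. Both new stereocentres are set by the enzyme: suprafacial delivery from iron-bound dioxygen makes the hydroxyls cis, and the chiral pocket exposes a single face of the bound arene, which gives the (1S,2S) sense. The selectivity that matters is regiochemical, oxygenation of the C3–C4 bond next to bromine and not of the C4–C5 bond, and it is secured by the binding mode of halobenzenes, in which a halogen sits deep in the pocket and holds the adjoining ring bond over iron. The two ring bonds that flank the dibromo unit are mirror-related, so they lead to the same constitution. Extraction from slightly basic medium avoids acid-catalysed dehydration of the diene diol to bromophenols.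

Step 2
Reactants: 4 2,4-dibromo-1-iodobenzene; 5 1,3-dibromobenzene
Product: 7 bis(2,4-dibromophenyl)iodonium trifluoromethanesulfonate, via hydroxy(triflyloxy)iodane 6 (not isolated)
Conditions: mCPBA (1.1 equiv), TfOH (3 equiv), ClCH2CH2Cl, 0 → 60 °C; Et2O trituration
Reagents that add atoms: trifluoromethanesulfonic acid, OS(=O)(=O)C(F)(F)F
Why: Peracid oxidation of the aryl iodide in triflic acid gives a trivalent iodine electrophile that attacks 1,3-dibromobenzene at C4, the position para to one bromine and ortho to the other, in the established one-pot electrophilic aromatic substitution route to diaryliodonium triflates; the symmetrical salt leaves no choice as to which aryl group is transferred in step 3.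

Step 3
Reactants: 3 (1S,2S)-3,4-dibromocyclohexa-3,5-diene-1,2-diol; 7 bis(2,4-dibromophenyl)iodonium trifluoromethanesulfonate
Product: 9 (1S,6S)-2,3-dibromo-6-(2,4-dibromophenoxy)cyclohexa-2,4-dien-1-ol, via disodium dienediolate 8 (not isolated)
Conditions: NaH (2.1 equiv), THF, 0 °C → rt; then 7 (1.0 equiv), 0 °C → rt; H2O quench
Reagents that add atoms: none
Why: The step is an O-arylation of an alkoxide by a diaryliodonium salt (ligand exchange at trivalent iodine, then ligand coupling with release of the aryl iodide), a metal-free aryl ether synthesis established for secondary and allylic alcohols; with both hydroxyls deprotonated, the more basic and less hindered alkoxide beside CH=CH (ring A C2–O) should couple first, the alkoxide beside C–Br being inductively deactivated and screened by the vinylic bromine, and the two stereocentres are untouched.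

Step 4
Reactants: 9 (1S,6S)-2,3-dibromo-6-(2,4-dibromophenoxy)cyclohexa-2,4-dien-1-ol
Product: 11 2,3-dibromo-6-(2,4-dibromophenoxy)phenol, via aryloxy dienone 10 (not isolated)
Conditions: Dess–Martin periodinane (1.1 equiv), pyridine (3 equiv), CH2Cl2, 0 °C → rt
Reagents that add atoms: none
Why: Dess–Martin oxidation of the remaining allylic carbinol gives the 6-aryloxycyclohexa-2,4-dienone, which is the keto tautomer of the target and still carries a hydrogen on its sp3 carbon, so that pyridine-assisted enolization, driven by the gain of aromaticity, should deliver the phenol and erase the last stereocentre.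

Compound list
1 | 1,2-dibromobenzene | Brc1ccccc1Br | starting material
2 | dioxygen | O=O | starting material
3 | (1S,2S)-3,4-dibromocyclohexa-3,5-diene-1,2-diol | O[C@H]1C=CC(Br)=C(Br)[C@H]1O | intermediate
4 | 2,4-dibromo-1-iodobenzene | Brc1ccc(I)c(Br)c1 | starting material
5 | 1,3-dibromobenzene | Brc1cccc(Br)c1 | starting material
6 | 2,4-dibromo-1-[hydroxy(trifluoromethanesulfonyloxy)-λ3-iodanyl]benzene | OI(OS(=O)(=O)C(F)(F)F)c1ccc(Br)cc1Br | intermediate (not isolated)
7 | bis(2,4-dibromophenyl)iodonium trifluoromethanesulfonate | Brc1ccc([I+]c2ccc(Br)cc2Br)c(Br)c1.[O-]S(=O)(=O)C(F)(F)F | intermediate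
8 | disodium (1S,2S)-3,4-dibromocyclohexa-3,5-diene-1,2-diolate | [Na+].[Na+].[O-][C@H]1C=CC(Br)=C(Br)[C@H]1[O-] | intermediate (not isolated)
9 | (1S,6S)-2,3-dibromo-6-(2,4-dibromophenoxy)cyclohexa-2,4-dien-1-ol | Brc1ccc(O[C@H]2C=CC(Br)=C(Br)[C@H]2O)c(Br)c1 | intermediate
10 | (6S)-2,3-dibromo-6-(2,4-dibromophenoxy)cyclohexa-2,4-dien-1-one | Brc1ccc(O[C@H]2C=CC(Br)=C(Br)C2=O)c(Br)c1 | intermediate (not isolated)
11 | 2,3-dibromo-6-(2,4-dibromophenoxy)phenol | Oc1c(Oc2ccc(Br)cc2Br)ccc(Br)c1Br | target

Total step count: 4. Longest linear sequence: 3 steps (1 → 3 → 9 → 11); step 2 supplies the arylating salt convergently.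

Steps most likely to fail

Step 3. The aryl group may be transferred to the wrong oxygen or to both, the allylic alkoxide may lose hydride to the iodonium salt instead of coupling, or the strongly basic dialkoxide may aromatize. The fallback sets out from 3 and comes back at 11; it fixes the regiochemistry with protecting groups and forms the diaryl ether on a phenol. Hindrance-controlled silylation of 3 (TBSCl, imidazole, DMF, −10 °C) should cap the hydroxyl remote from bromine and give (1S,6S)-2,3-dibromo-6-[(tert-butyldimethylsilyl)oxy]cyclohexa-2,4-dien-1-ol F1. Dess–Martin oxidation (pyridine, CH2Cl2, 0 °C) should give (6S)-2,3-dibromo-6-[(tert-butyldimethylsilyl)oxy]cyclohexa-2,4-dien-1-one F2, which enolizes in the flask to 2,3-dibromo-6-[(tert-butyldimethylsilyl)oxy]phenol F3. MOMCl/iPr2NEt in CH2Cl2 should protect the phenol next to bromine as tert-butyl[3,4-dibromo-2-(methoxymethoxy)phenoxy]dimethylsilane F4, and TBAF in THF should free the other oxygen to give 3,4-dibromo-2-(methoxymethoxy)phenol F5. Arylation of this phenol with salt 7 (K2CO3, MeCN, 40 °C), the routine coupling of a phenoxide with a diaryliodonium salt, should give 1,2-dibromo-4-(2,4-dibromophenoxy)-3-(methoxymethoxy)benzene F6, and HCl in MeOH should remove the acetal to give 11.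

Step 1. The dense, poorly soluble and cytotoxic substrate may stall the culture, or the diol may be lost by dehydration or by further enzymatic dehydrogenation. The fallback sets out from 1 and comes back at 11; it introduces the two ring A oxygens one after the other by chemical means. Deprotonation of 1 next to bromine with LDA (lithium diisopropylamide) in THF at −78 °C should give (2,3-dibromophenyl)lithium F7, which is trapped cold with B(OMe)3 and hydrolysed with aqueous HCl to (2,3-dibromophenyl)boronic acid F8. H2O2/NaOH should oxidize it to 2,3-dibromophenol F9. Magnesium-mediated ortho-formylation (MgCl2, Et3N, paraformaldehyde, MeCN, reflux) at the only free ortho position should give 3,4-dibromo-2-hydroxybenzaldehyde F10, and MOMCl/iPr2NEt then 3,4-dibromo-2-(methoxymethoxy)benzaldehyde F11. Baeyer–Villiger oxidation with mCPBA should give 3,4-dibromo-2-(methoxymethoxy)phenyl formate F12, which K2CO3 in MeOH cleaves to the phenol F5 of the preceding fallback; arylation with 7 to F6 and acid cleavage to 11 follow as described there.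

Step 2. Electrophilic substitution of the doubly deactivated arene by an electron-poor trivalent iodine species may be too slow, so that the iodane decomposes before the second C–I bond is formed. The fallback sets out from 4 and comes back at 9. Oxidation of 4 with mCPBA and TsOH·H2O in MeCN at 75 °C should give 2,4-dibromo-1-[hydroxy(tosyloxy)-λ3-iodanyl]benzene F13, which is captured in the same pot by the far more nucleophilic 1,3,5-trimethoxybenzene to give (2,4-dibromophenyl)(2,4,6-trimethoxyphenyl)iodonium 4-methylbenzenesulfonate F14. In step 3 this salt replaces 7: the electron-rich trimethoxyphenyl group stays on iodine as a spectator and the electron-poor 2,4-dibromophenyl group should be transferred to dialkoxide 8 to give 9.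

Further compounds
F1 | step 3 | (1S,6S)-2,3-dibromo-6-[(tert-butyldimethylsilyl)oxy]cyclohexa-2,4-dien-1-ol | CC(C)(C)[Si](C)(C)O[C@H]1C=CC(Br)=C(Br)[C@H]1O
F2 | step 3 | (6S)-2,3-dibromo-6-[(tert-butyldimethylsilyl)oxy]cyclohexa-2,4-dien-1-one | CC(C)(C)[Si](C)(C)O[C@H]1C=CC(Br)=C(Br)C1=O
F3 | step 3 | 2,3-dibromo-6-[(tert-butyldimethylsilyl)oxy]phenol | CC(C)(C)[Si](C)(C)Oc1ccc(Br)c(Br)c1O
F4 | step 3 | tert-butyl[3,4-dibromo-2-(methoxymethoxy)phenoxy]dimethylsilane | COCOc1c(O[Si](C)(C)C(C)(C)C)ccc(Br)c1Br
F5 | step 3 | 3,4-dibromo-2-(methoxymethoxy)phenol | COCOc1c(O)ccc(Br)c1Br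
F6 | step 3 | 1,2-dibromo-4-(2,4-dibromophenoxy)-3-(methoxymethoxy)benzene | COCOc1c(Oc2ccc(Br)cc2Br)ccc(Br)c1Br
F7 | step 1 | (2,3-dibromophenyl)lithium | [Li]c1cccc(Br)c1Br
F8 | step 1 | (2,3-dibromophenyl)boronic acid | OB(O)c1cccc(Br)c1Br
F9 | step 1 | 2,3-dibromophenol | Oc1cccc(Br)c1Br
F10 | step 1 | 3,4-dibromo-2-hydroxybenzaldehyde | O=Cc1ccc(Br)c(Br)c1O
F11 | step 1 | 3,4-dibromo-2-(methoxymethoxy)benzaldehyde | COCOc1c(C=O)ccc(Br)c1Br
F12 | step 1 | 3,4-dibromo-2-(methoxymethoxy)phenyl formate | COCOc1c(OC=O)ccc(Br)c1Br
F13 | step 2 | 2,4-dibromo-1-[hydroxy(tosyloxy)-λ3-iodanyl]benzene | Cc1ccc(cc1)S(=O)(=O)OI(O)c1ccc(Br)cc1Br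
F14 | step 2 | (2,4-dibromophenyl)(2,4,6-trimethoxyphenyl)iodonium 4-methylbenzenesulfonate | COc1cc(OC)c([I+]c2ccc(Br)cc2Br)c(OC)c1.Cc1ccc(cc1)S(=O)(=O)[O-]
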